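## Structural features

The target is a flavanone: benzene ring A is fused through C4a and C8a to the six-membered dihydropyranone ring C (O1, C2, C3, C4), and the 4-hydroxyphenyl ring B sits on C2. C2 is the only stereocenter (S) and has no neighbouring stereocenter. It is benzylic, bonded to O1 and β to the C4 carbonyl, so it can be lost by retro-oxa-Michael opening under base or by ionisation of the O1–C2 bond under acid, the latter helped by the para oxygen of ring B. Ring A carries a hydroxyl at C5 hydrogen-bonded to the C4 carbonyl, a prenyl group at C6, a methoxy group at C7 and hydrogen at C8, so three phloroglucinol oxygens must be told apart and the prenyl group must go to C6, not C8. The fragile groups are the prenyl alkene (it cyclises onto the neighbouring 5-hydroxyl under strong Brønsted or Lewis acid), the two free phenols, and C2 itself. The real difficulty is therefore fixing C2 without passing through an equilibrating open-chain enone, together with the regiochemistry of ring A. The key step uses the position of the C3–C4 bond between C4 (on C4a) and C2 (tied to C8a through O1): once the O1–C2 ether with a vinyl group on C2 exists and C4 is an enol silane, C3=C4 can be closed by metathesis with both partners held ortho on ring A, leaving the C2–H and O1–C2 bonds untouched. O5 and O4' are carried as methoxymethyl ethers, not O5 as a methyl ether, so that no ether-cleaving Lewis acid is needed beside the prenyl group after the stereocenter is in place.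

## Logic of the disconnections

18 is traced back to 16 without cutting a skeletal bond: only the O–Si bond at C4 and the two O–CH2 bonds at O5 and O4' are broken. All three groups belong to one acid-labile family, so a single mild methanolysis, passing through 17, should unveil the ketone and both phenols. The gain is a one-step end game with no demethylation. The demand is an acid weak enough to leave the prenyl group beside the new 5-hydroxyl and the C2 centre alone.

16 is cut at C3=C4, which returns 15 once the two alkene carbons lost in the forward step are restored. This cut opens ring C while the O1–C2 stereocenter and every substituent of ring A stay in place, and it reduces the bicyclic core to an aryl ether with two terminal alkene units. The forward step must start at the monosubstituted vinyl group, close onto a hindered 1,1-disubstituted enol ether, spare the prenyl alkene and not migrate the allylic double bond.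

15 goes back to 13 by cutting the enol O–Si bond. The simplification is a plain methyl ketone. The demand is a base that removes only the acetyl proton (through 14), with no Lewis acid that could ionise the O1–C2 bond or the acetals.

13 is cut at O1–C2 into 7 and 11. This is the one bond to the stereocenter that can be made from two achiral partners under catalyst control, and it halves the molecule. The forward step must give the branched ether, select one face, attack through oxygen and not carbon of the chelated phenoxide 12, and give a product that does not re-ionise.

11 is taken back through 10 and 9 to 8 by functional-group changes only (carbonate C–O, ester to alcohol, phenol O–C). 8 already carries the E double bond, which only has to be preserved.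

7 is traced to 4 by cutting the bond between C6 of the future ring A and the prenyl CH2 and rejoining the prenyl group to oxygen. The forward rearrangement, through 5 and 6, places the prenyl group on the carbon para to the ether oxygen, between the methoxy and methoxymethoxy groups, and frees exactly the phenol needed for 13. Regiochemistry is thus settled by mechanism, without a directing group or halogen. The demands are that the second sigmatropic shift outruns tautomerisation of 5 and that the acetal survives the heat.

4 is cut at its O–prenyl bond into 2 and 3, and 2 at its O–CH2 bond back to 1. The two hydroxyls of 1 are equivalent, so one protection desymmetrises ring A. The forward steps must stop at mono-protection and alkylate oxygen, not carbon.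

## Other disconnections considered

Alternative 1: The cut is the C2–C3 bond of ring C. Forward, the enol acetal A2 (a 4-methylidene-1,3-benzodioxine with ring B on its acetal carbon) is ionised at the acetal C–O bond by a chiral aluminium Lewis acid. The released aluminium enolate adds through carbon to the oxocarbenium carbon (Petasis–Ferrier rearrangement), which forms C2–C3, closes ring C and should give the protected flavanone A1.
- In its favour: ring closure and stereocenter come in one step, no carbon is discarded, and neither iridium nor ruthenium is needed. On atom economy and catalyst cost it is the better plan, and on step count up to the closed ring it is at least the equal.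
- Against it: the acetal stereocenter is erased on ionisation, so all enantiocontrol must come from the Lewis acid acting on a planar, strongly stabilised aryl oxocarbenium ion paired with an enolate. That mode of control is not established for this rearrangement, and a racemic background path is likely. The Lewis acid also meets the prenyl alkene and an electron-rich ring A. A1 has a methyl ether at O5, so a selective demethylation beside the prenyl group follows on a flavanone with a labile C2.
- Comparison: the chosen plan separates the tasks. C2 is set by a well-understood catalyst-controlled substitution, and ring C is closed by a step that cannot touch it.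

Alternative 2: The cut runs through ring A at C5–C6, C7–C8 and C4a–C5. Ring C with its stereocenter exists first as the dihydropyranone A4, which carries a diazoacetyl group on the carbon that becomes C8a, and ring A is assembled last from A4 and the alkynyl ether A5. Forward, irradiation triggers a Wolff rearrangement, followed by ketene–alkyne [2+2] cycloaddition, four-electron ring opening, six-electron ring closure and tautomerisation (Danheiser benzannulation), which should give A3 with a free C5 phenol.
- In its favour: the mechanism itself puts the hydroxyl at C5, the methoxy group at C7 and the prenyl group at C6 with no protecting group on ring A. On this point it is better than the chosen plan. A3 is one fluoride desilylation from 18, an end game equal to the chosen one or milder.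
- Against it: A4 needs an enantioselective dihydropyranone synthesis with a carboxyl handle at the right carbon and then conversion to the diazoketone, so the longest sequence would probably be longer, with a diazo handling hazard. The key step exposes a 2-aryl dihydropyranone and then a flavanone to ultraviolet light and heat; both can open at O1–C2, so C2 is at risk. A5 is a volatile, sensitive ynol ether whose doubly activated methylene can isomerise.
- Comparison: the alternative is more elegant on ring A but moves the stereochemical risk to the last stage. The chosen plan keeps C2 away from light, strong acid and base once it is set.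

Alternative 3: The cuts are C4a–C4, C4–C3 and O1–C2, which divide the flavone A6 into the iodophenol A7, carbon monoxide A9 and the arylacetylene A8. Forward, zerovalent palladium inserts into the C–I bond of A7, takes up A9, couples with A8, and the resulting ynone closes by 6-endo attack of the phenol oxygen to give A6.
- In its favour: it is the most convergent way to the full carbon skeleton, the reaction type is well established, and the components are simple. On convergence and step count to the skeleton it is the better plan.
- Against it: A6 is flat at C2, so the key step does not address the stereocenter. It would have to come from an enantioselective reduction of C2=C3 to A10 in the presence of the prenyl alkene, a chemoselectivity that hydrogenation catalysts do not readily grant. The closure can also go 5-exo to an aurone. A6 and A10 carry a methyl ether at O5, so a late selective demethylation is again needed.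
- Comparison: the chosen plan is longer to the ring but sets C2 early and needs neither a reduction nor a late ether cleavage. On total step count to 18 the two would end close to equal; on risk the chosen plan is lower.

Key step: step 9

Assumption: L is O,O'-(1,1'-binaphthalene-2,2'-diyl) N,N-bis(1-phenylethyl)phosphoramidite, and its (Sa,Sc,Sc) enantiomer is taken to steer the phenoxide to the face that gives the (S) ether; if the facial sense is the reverse, the mirror-image ligand is used and nothing else changes.

## Route

Step 1  
Reactants: 1 1-(2,6-dihydroxy-4-methoxyphenyl)ethanone  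
Product: 2 1-[2-hydroxy-4-methoxy-6-(methoxymethoxy)phenyl]ethanone  
Conditions: MOMCl (1.1 equiv), i-Pr2NEt, CH2Cl2, 0 °C → rt  
Reagents that add atoms: chloromethyl methyl ether, COCCl  
Why: O-alkylation (MOM protection) of one of two equivalent phenols; once the first ether has formed, the remaining hydroxyl is locked in a hydrogen bond to the acetyl oxygen and should be too unreactive toward the amine base and MOMCl for a second protection.

Step 2  
Reactants: 2 1-[2-hydroxy-4-methoxy-6-(methoxymethoxy)phenyl]ethanone; 3 1-bromo-3-methylbut-2-ene (prenyl bromide)  
Product: 4 1-[4-methoxy-2-(methoxymethoxy)-6-(3-methylbut-2-enoxy)phenyl]ethanone  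
Conditions: K2CO3, acetone, reflux  
Reagents that add atoms: none  
Why: Williamson ether synthesis on the chelated phenol with an allylic bromide; carbonate in a polar aprotic solvent favours attack through oxygen over ring carbon, and the ketone and acetal are inert.

Step 3  
Reactants: 4 1-[4-methoxy-2-(methoxymethoxy)-6-(3-methylbut-2-enoxy)phenyl]ethanone  
Product: 7 1-[6-hydroxy-4-methoxy-2-(methoxymethoxy)-3-(3-methylbut-2-enyl)phenyl]ethanone, via ortho-dienone 5 (not isolated), via para-dienone 6 (not isolated)  
Conditions: PhNEt2, 200 °C, sealed tube, Ar  
Reagents that add atoms: none  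
Why: Aromatic Claisen rearrangement followed by Cope rearrangement (para-Claisen–Cope): either ortho dienone passes the allyl unit on to the para carbon between the methoxy and methoxymethoxy groups, the only place where rearomatisation restores a normal prenyl group and a free, chelated phenol. The basic aniline solvent shields the acetal and the product from acid-catalysed side reactions.

Step 4  
Reactants: 8 methyl (E)-3-(4-hydroxyphenyl)prop-2-enoate  
Product: 9 methyl (E)-3-[4-(methoxymethoxy)phenyl]prop-2-enoate  
Conditions: MOMCl, i-Pr2NEt, CH2Cl2, 0 °C → rt  
Reagents that add atoms: chloromethyl methyl ether, COCCl  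
Why: MOM protection of the phenol under a hindered amine base, which leaves the ester and the E alkene untouched and removes the competing oxygen nucleophile for step 7.

Step 5  
Reactants: 9 methyl (E)-3-[4-(methoxymethoxy)phenyl]prop-2-enoate  
Product: 10 (E)-3-[4-(methoxymethoxy)phenyl]prop-2-en-1-ol  
Conditions: i-Bu2AlH (2.2 equiv), CH2Cl2, −78 °C; aq. KNaC4H4O6 work-up  
Reagents that add atoms: none  
Why: 1,2-Reduction of the conjugated ester by the aluminium hydride at low temperature should give the allylic alcohol without conjugate reduction or loss of the acetal; the E geometry is retained.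

Step 6  
Reactants: 10 (E)-3-[4-(methoxymethoxy)phenyl]prop-2-en-1-ol  
Product: 11 methyl (E)-3-[4-(methoxymethoxy)phenyl]prop-2-enyl carbonate  
Conditions: ClCO2Me, pyridine, CH2Cl2, 0 °C  
Reagents that add atoms: methyl chloroformate, COC(=O)Cl  
Why: Acylation of the primary allylic alcohol gives the carbonate leaving group needed for oxidative addition to iridium; the basic medium protects the acid-sensitive electron-rich cinnamyl system.

Step 7  
Reactants: 7 1-[6-hydroxy-4-methoxy-2-(methoxymethoxy)-3-(3-methylbut-2-enyl)phenyl]ethanone; 11 methyl (E)-3-[4-(methoxymethoxy)phenyl]prop-2-enyl carbonate  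
Product: 13 1-[4-methoxy-2-(methoxymethoxy)-6-{(1S)-1-[4-(methoxymethoxy)phenyl]prop-2-enoxy}-3-(3-methylbut-2-enyl)phenyl]ethanone, via lithium phenolate 12 (not isolated)  
Conditions: 7, LiN(SiMe3)2 (1.0 equiv), THF, 0 °C; then 11 (1.2 equiv), [Ir(cod)Cl]2 (2 mol %), (Sa,Sc,Sc)-L (4 mol %, pre-activated with n-PrNH2 at 50 °C), THF, rt  
Reagents that add atoms: none  
Why: Iridium-catalysed asymmetric allylic etherification: ionisation of the carbonate gives an allyliridium complex, and phenoxide 12 attacks its aryl-substituted terminus anti to the metal, which should give the branched ether. The C2 configuration (S) is set by catalyst control from the cyclometalated phosphoramidite complex, and one equivalent of amide base deprotonates only the phenol, leaving the methyl ketone alone.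

Step 8  
Reactants: 13 1-[4-methoxy-2-(methoxymethoxy)-6-{(1S)-1-[4-(methoxymethoxy)phenyl]prop-2-enoxy}-3-(3-methylbut-2-enyl)phenyl]ethanone  
Product: 15 tert-butyl{1-[4-methoxy-2-(methoxymethoxy)-6-{(1S)-1-[4-(methoxymethoxy)phenyl]prop-2-enoxy}-3-(3-methylbut-2-enyl)phenyl]ethenoxy}dimethylsilane, via potassium enolate 14 (not isolated)  
Conditions: KN(SiMe3)2 (1.1 equiv), THF, −78 °C; then TBSCl, −78 → 0 °C  
Reagents that add atoms: tert-butylchlorodimethylsilane, CC(C)(C)[Si](C)(C)Cl  
Why: Silyl enol ether formation by deprotonation of the methyl ketone and O-silylation of the potassium enolate; the amide base is too weak to remove the C2–H, and the absence of any Lewis acid keeps the ionisable O1–C2 bond and both acetals intact.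

Step 9  
Reactants: 15 tert-butyl{1-[4-methoxy-2-(methoxymethoxy)-6-{(1S)-1-[4-(methoxymethoxy)phenyl]prop-2-enoxy}-3-(3-methylbut-2-enyl)phenyl]ethenoxy}dimethylsilane  
Product: 16 tert-butyl{[(2S)-7-methoxy-5-(methoxymethoxy)-2-[4-(methoxymethoxy)phenyl]-6-(3-methylbut-2-enyl)-2H-chromen-4-yl]oxy}dimethylsilane  
Conditions: second-generation Grubbs catalyst RuCl2(=CHPh)(H2IMes)(PCy3) (10 mol %), 1,4-benzoquinone (10 mol %), toluene (0.005 M), 60 °C, Ar sparge, dark  
Reagents that add atoms: none  
Why: The ruthenium benzylidene exchanges onto the unhindered monosubstituted vinyl group of 15 to give a new alkylidene at C3; [2+2] cycloaddition with the 1,1-disubstituted silyl enol ether held ortho on ring A and cycloreversion release Ru=CH2 and the C3=C4 bond, with ethene as the only co-product. The closest known reaction type is ring-closing metathesis of a terminal alkene with a silyl enol ether to a cyclic enol silane, as used for 4-silyloxy-1,2-dihydroquinolines and carbocyclic enol silanes. Ring C closes as a six-membered ring with the new double bond endocyclic, the two reacting carbons being attached to adjacent positions of the benzene ring. No stereocenter is formed, and C2 is carried through because neither its C–H nor its C–O bond takes part. The step needs chemoselectivity among three alkenes: the vinyl group initiates because it is the only monosubstituted one, the enol ether reacts only intramolecularly, and the trisubstituted prenyl alkene is slow and cannot form a reasonable ring with either partner. High dilution and an argon sparge favour closure over dimerisation and remove ethene, while 1,4-benzoquinone intercepts ruthenium hydrides that would otherwise shift the allylic double bond and destroy C2. Moderate temperature and exclusion of light guard the 2H-chromene against electrocyclic ring opening.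

Step 10  
Reactants: 16 tert-butyl{[(2S)-7-methoxy-5-(methoxymethoxy)-2-[4-(methoxymethoxy)phenyl]-6-(3-methylbut-2-enyl)-2H-chromen-4-yl]oxy}dimethylsilane  
Product: 18 (2S)-5-hydroxy-2-(4-hydroxyphenyl)-7-methoxy-6-(3-methylbut-2-enyl)-2,3-dihydrochromen-4-one, via bis-MOM flavanone 17 (not isolated)  
Conditions: HCl (1.25 M in MeOH), THF, 0 °C → rt  
Reagents that add atoms: none  
Why: Acid-catalysed methanolysis: protonation of the enol silane at C3 and loss of silicon give ketone 17, then both MOM acetals are transferred to methanol (acetal exchange), the one at O5 being activated by the neighbouring carbonyl. No base is present, so ring C cannot open by retro-oxa-Michael reaction, and dilute acid at room temperature should be too mild to cyclise the prenyl group onto the new 5-hydroxyl.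

## Compound list

1 | 1-(2,6-dihydroxy-4-methoxyphenyl)ethanone | CC(=O)c1c(O)cc(OC)cc1O | starting material  
2 | 1-[2-hydroxy-4-methoxy-6-(methoxymethoxy)phenyl]ethanone | CC(=O)c1c(O)cc(OC)cc1OCOC | intermediate  
3 | 1-bromo-3-methylbut-2-ene (prenyl bromide) | CC(C)=CCBr | starting material  
4 | 1-[4-methoxy-2-(methoxymethoxy)-6-(3-methylbut-2-enoxy)phenyl]ethanone | CC(=O)c1c(OCC=C(C)C)cc(OC)cc1OCOC | intermediate  
5 | 2-acetyl-5-methoxy-3-(methoxymethoxy)-6-(2-methylbut-3-en-2-yl)cyclohexa-2,4-dien-1-one (racemic, transient) | CC(=O)C1=C(OCOC)C=C(OC)C(C(C)(C)C=C)C1=O | intermediate  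
6 | 2-acetyl-5-methoxy-3-(methoxymethoxy)-4-(3-methylbut-2-enyl)cyclohexa-2,5-dien-1-one (racemic, transient) | CC(=O)C1=C(OCOC)C(CC=C(C)C)C(OC)=CC1=O | intermediate  
7 | 1-[6-hydroxy-4-methoxy-2-(methoxymethoxy)-3-(3-methylbut-2-enyl)phenyl]ethanone | CC(=O)c1c(O)cc(OC)c(CC=C(C)C)c1OCOC | intermediate  
8 | methyl (E)-3-(4-hydroxyphenyl)prop-2-enoate | COC(=O)/C=C/c1ccc(O)cc1 | starting material  
9 | methyl (E)-3-[4-(methoxymethoxy)phenyl]prop-2-enoate | COC(=O)/C=C/c1ccc(OCOC)cc1 | intermediate  
10 | (E)-3-[4-(methoxymethoxy)phenyl]prop-2-en-1-ol | OC/C=C/c1ccc(OCOC)cc1 | intermediate  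
11 | methyl (E)-3-[4-(methoxymethoxy)phenyl]prop-2-enyl carbonate | COC(=O)OC/C=C/c1ccc(OCOC)cc1 | intermediate  
12 | lithium 2-acetyl-5-methoxy-3-(methoxymethoxy)-4-(3-methylbut-2-enyl)phenolate | [Li+].[O-]c1cc(OC)c(CC=C(C)C)c(OCOC)c1C(C)=O | intermediate  
13 | 1-[4-methoxy-2-(methoxymethoxy)-6-{(1S)-1-[4-(methoxymethoxy)phenyl]prop-2-enoxy}-3-(3-methylbut-2-enyl)phenyl]ethanone | CC(=O)c1c(O[C@@H](C=C)c2ccc(OCOC)cc2)cc(OC)c(CC=C(C)C)c1OCOC | intermediate  
14 | potassium 1-[4-methoxy-2-(methoxymethoxy)-6-{(1S)-1-[4-(methoxymethoxy)phenyl]prop-2-enoxy}-3-(3-methylbut-2-enyl)phenyl]ethenolate | [K+].[O-]C(=C)c1c(O[C@@H](C=C)c2ccc(OCOC)cc2)cc(OC)c(CC=C(C)C)c1OCOC | intermediate  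
15 | tert-butyl{1-[4-methoxy-2-(methoxymethoxy)-6-{(1S)-1-[4-(methoxymethoxy)phenyl]prop-2-enoxy}-3-(3-methylbut-2-enyl)phenyl]ethenoxy}dimethylsilane | COc1cc(O[C@@H](C=C)c2ccc(OCOC)cc2)c(C(=C)O[Si](C)(C)C(C)(C)C)c(OCOC)c1CC=C(C)C | intermediate  
16 | tert-butyl{[(2S)-7-methoxy-5-(methoxymethoxy)-2-[4-(methoxymethoxy)phenyl]-6-(3-methylbut-2-enyl)-2H-chromen-4-yl]oxy}dimethylsilane | COc1cc2c(c(OCOC)c1CC=C(C)C)C(O[Si](C)(C)C(C)(C)C)=C[C@@H](c1ccc(OCOC)cc1)O2 | intermediate  
17 | (2S)-7-methoxy-5-(methoxymethoxy)-2-[4-(methoxymethoxy)phenyl]-6-(3-methylbut-2-enyl)-2,3-dihydrochromen-4-one | COc1cc2c(c(OCOC)c1CC=C(C)C)C(=O)C[C@@H](c1ccc(OCOC)cc1)O2 | intermediate  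
18 | (2S)-5-hydroxy-2-(4-hydroxyphenyl)-7-methoxy-6-(3-methylbut-2-enyl)-2,3-dihydrochromen-4-one | COc1cc2c(c(O)c1CC=C(C)C)C(=O)C[C@@H](c1ccc(O)cc1)O2 | target  

## Step count and least certain steps

Total: 10 steps. Longest linear sequence: 7 steps (steps 1, 2, 3, 7, 8, 9, 10); steps 4–6 form the second branch.

Step 9 (key step). The most likely failure is slow closure onto the hindered, electron-rich enol ether, which sits between two ortho substituents. The loaded alkylidene could then dimerise the vinyl ends or decay to hydride species that migrate the terminal double bond of the allylic ether, which would erase C2; loss of the silyl group on adventitious acid would stop the reaction altogether. Fallback: ring C is built without metathesis, by aryl transfer to a chromone. It sets out from 7. Condensation with N,N-dimethylformamide dimethyl acetal (toluene, 90 °C) should give (E)-3-(dimethylamino)-1-[6-hydroxy-4-methoxy-2-(methoxymethoxy)-3-(3-methylbut-2-enyl)phenyl]prop-2-en-1-one F1. F1 should close under mild acid (AcOH, 50 °C) with loss of dimethylamine to 7-methoxy-5-(methoxymethoxy)-6-(3-methylbut-2-enyl)chromen-4-one F2. Enantioselective conjugate addition of 4-(methoxymethoxy)phenylboronic acid under Pd(OCOCF3)2 and the enantiomer of 4-tert-butyl-2-(pyridin-2-yl)-4,5-dihydrooxazole that delivers the (2S) product (NH4PF6, H2O, ClCH2CH2Cl, 60 °C) would then form the C2–aryl bond. The fallback comes back to the route at 17, which is deprotected under the conditions of step 10.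

Step 7. The lithium phenoxide 12 is chelated by the acetyl group and is a weak nucleophile, so substitution may be slow. Because the acylphenoxide is also a fair leaving group, the product may re-ionise on the catalyst, which would erode both the branched selectivity and the enantiomeric purity; attack through the free ring carbon is a further possible leak. Fallback: the configuration is taken from a resolved alcohol and transferred stereospecifically. It sets out from 7. Commercial 4-(methoxymethoxy)benzaldehyde and CH2=CHMgBr (THF, 0 °C) give racemic 1-[4-(methoxymethoxy)phenyl]prop-2-en-1-ol F3. Lipase-catalysed acetylation (immobilised Candida antarctica lipase B, vinyl acetate) should leave (1S)-1-[4-(methoxymethoxy)phenyl]prop-2-en-1-ol F4 while the other enantiomer is removed as (1R)-1-[4-(methoxymethoxy)phenyl]prop-2-enyl acetate F5. F4 is converted (ClCO2Me, pyridine) to methyl (1S)-1-[4-(methoxymethoxy)phenyl]prop-2-enyl carbonate F6. Substitution of F6 by 7 under [(C5Me5)Ru(NCMe)3]PF6 (THF, rt), a branched-selective reaction expected to go with overall retention, comes back to the route at 13.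

Step 3. The ortho dienone 5 can tautomerise before the Cope shift, which would leave a 1,1-dimethylallyl group on the wrong carbon, and prolonged heating may cleave the acetal beside the acetyl group. Fallback: the prenyl group is put on carbon directly and the two hydroxyls are told apart by size. It sets out from 1. C-Prenylation with 3 (DBU, THF, rt) gives 1-[2,6-dihydroxy-4-methoxy-3-(3-methylbut-2-enyl)phenyl]ethanone F7. The less hindered hydroxyl is silylated (i-Pr3SiCl, imidazole, DMF) to 1-[2-hydroxy-4-methoxy-3-(3-methylbut-2-enyl)-6-(triisopropylsilyloxy)phenyl]ethanone F8. The remaining hindered hydroxyl is protected (NaH, MOMCl, DMF, 0 °C) to 1-[4-methoxy-2-(methoxymethoxy)-3-(3-methylbut-2-enyl)-6-(triisopropylsilyloxy)phenyl]ethanone F9. Buffered fluoride (Bu4NF, AcOH, THF) removes the silyl group, and the fallback comes back to the route at 7.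

Step 10. The 4'-MOM ether cleaves more slowly than the other two groups; if the acid has to be strengthened or warmed, cyclisation of the prenyl group onto the freed 5-hydroxyl and acid-promoted opening at O1–C2 become possible. Fallback: the protic acid is replaced by a two-stage, non-protic sequence. It sets out from 16. Bu4NF buffered with AcOH (THF, 0 °C) cleaves only the enol silane and gives 17, now isolated. Me3SiOTf with 2,2'-bipyridyl (CH3CN, 0 °C) exchanges both aryl MOM ethers for silyl ethers, giving (2S)-7-methoxy-6-(3-methylbut-2-enyl)-5-(trimethylsilyloxy)-2-[4-(trimethylsilyloxy)phenyl]-2,3-dihydrochromen-4-one F10. Aqueous work-up hydrolyses F10, and the fallback comes back to the route at 18.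

## Further compounds

F1 | step 9 | (E)-3-(dimethylamino)-1-[6-hydroxy-4-methoxy-2-(methoxymethoxy)-3-(3-methylbut-2-enyl)phenyl]prop-2-en-1-one | CN(C)/C=C/C(=O)c1c(O)cc(OC)c(CC=C(C)C)c1OCOC  
F2 | step 9 | 7-methoxy-5-(methoxymethoxy)-6-(3-methylbut-2-enyl)chromen-4-one | COc1cc2occc(=O)c2c(OCOC)c1CC=C(C)C  
F3 | step 7 | racemic 1-[4-(methoxymethoxy)phenyl]prop-2-en-1-ol | OC(C=C)c1ccc(OCOC)cc1  
F4 | step 7 | (1S)-1-[4-(methoxymethoxy)phenyl]prop-2-en-1-ol | O[C@@H](C=C)c1ccc(OCOC)cc1  
F5 | step 7 | (1R)-1-[4-(methoxymethoxy)phenyl]prop-2-enyl acetate | CC(=O)O[C@H](C=C)c1ccc(OCOC)cc1  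
F6 | step 7 | methyl (1S)-1-[4-(methoxymethoxy)phenyl]prop-2-enyl carbonate | COC(=O)O[C@@H](C=C)c1ccc(OCOC)cc1  
F7 | step 3 | 1-[2,6-dihydroxy-4-methoxy-3-(3-methylbut-2-enyl)phenyl]ethanone | CC(=O)c1c(O)cc(OC)c(CC=C(C)C)c1O  
F8 | step 3 | 1-[2-hydroxy-4-methoxy-3-(3-methylbut-2-enyl)-6-(triisopropylsilyloxy)phenyl]ethanone | CC(=O)c1c(O[Si](C(C)C)(C(C)C)C(C)C)cc(OC)c(CC=C(C)C)c1O  
F9 | step 3 | 1-[4-methoxy-2-(methoxymethoxy)-3-(3-methylbut-2-enyl)-6-(triisopropylsilyloxy)phenyl]ethanone | CC(=O)c1c(O[Si](C(C)C)(C(C)C)C(C)C)cc(OC)c(CC=C(C)C)c1OCOC  
F10 | step 10 | (2S)-7-methoxy-6-(3-methylbut-2-enyl)-5-(trimethylsilyloxy)-2-[4-(trimethylsilyloxy)phenyl]-2,3-dihydrochromen-4-one | COc1cc2c(c(O[Si](C)(C)C)c1CC=C(C)C)C(=O)C[C@@H](c1ccc(O[Si](C)(C)C)cc1)O2  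
A1 | alternative 1 | (2S)-5,7-dimethoxy-6-(3-methylbut-2-enyl)-2-[4-(triisopropylsilyloxy)phenyl]-2,3-dihydrochromen-4-one | COc1cc2c(c(OC)c1CC=C(C)C)C(=O)C[C@@H](c1ccc(O[Si](C(C)C)(C(C)C)C(C)C)cc1)O2  
A2 | alternative 1 | 5,7-dimethoxy-4-methylidene-6-(3-methylbut-2-enyl)-2-[4-(triisopropylsilyloxy)phenyl]-4H-1,3-benzodioxine | C=C1OC(c2ccc(O[Si](C(C)C)(C(C)C)C(C)C)cc2)Oc2cc(OC)c(CC=C(C)C)c(OC)c21  
A3 | alternative 2 | (2S)-5-hydroxy-7-methoxy-6-(3-methylbut-2-enyl)-2-[4-(triisopropylsilyloxy)phenyl]-2,3-dihydrochromen-4-one | COc1cc2c(c(O)c1CC=C(C)C)C(=O)C[C@@H](c1ccc(O[Si](C(C)C)(C(C)C)C(C)C)cc1)O2  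
A4 | alternative 2 | 2-diazo-1-[(2S)-4-oxo-2-[4-(triisopropylsilyloxy)phenyl]-2,3-dihydropyran-6-yl]ethanone | [N-]=[N+]=CC(=O)C1=CC(=O)C[C@@H](c2ccc(O[Si](C(C)C)(C(C)C)C(C)C)cc2)O1  
A5 | alternative 2 | 1-methoxy-5-methylhex-4-en-1-yne | COC#CCC=C(C)C  
A6 | alternative 3 | 5,7-dimethoxy-2-[4-(methoxymethoxy)phenyl]-6-(3-methylbut-2-enyl)chromen-4-one | COc1cc2oc(-c3ccc(OCOC)cc3)cc(=O)c2c(OC)c1CC=C(C)C  
A7 | alternative 3 | 2-iodo-3,5-dimethoxy-4-(3-methylbut-2-enyl)phenol | Oc1cc(OC)c(CC=C(C)C)c(OC)c1I  
A8 | alternative 3 | 1-ethynyl-4-(methoxymethoxy)benzene | C#Cc1ccc(OCOC)cc1  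
A9 | alternative 3 | carbon monoxide | [C-]#[O+]  
A10 | alternative 3 | (2S)-5,7-dimethoxy-2-[4-(methoxymethoxy)phenyl]-6-(3-methylbut-2-enyl)-2,3-dihydrochromen-4-one | COc1cc2c(c(OC)c1CC=C(C)C)C(=O)C[C@@H](c1ccc(OCOC)cc1)O2  
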